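The route rests on cutting C7–C1, the bond from the benzylic CH2 to ring A (the 3-methoxy-4,5-dihydroxyphenyl ring), together with the adjacent C8–H bond. The unit ring A–C7H2–C8H(C9H3)– is the retron of an anti-Markovnikov hydroarylation, so C7=C8 is carried as a 1,1-disubstituted alkene. One dual copper hydride/palladium step joins a ring A bromide to this alkene, forms C7–C1 and sets C8 under ligand control. The precursor, ring B–C7'H2–C8'H(CH3)–C(CH3)=CH2, holds only the C8' centre, which comes from sparteine-directed lithiation–borylation and Zweifel olefination. Three benzyl ethers are removed in a final hydrogenolysis.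

Key step: step 8

Atom labels (lignan numbering): ring A has C1 as its alkyl-bearing carbon. C7 is its benzylic CH2, C8 the adjacent methine and C9 the methyl on C8. Ring B (4-hydroxy-3,5-dimethoxyphenyl), C7', C8' and C9' are the counterparts in the other half. The target is (8R,8'R).

Assumption: (R)-DTBM-SEGPHOS is taken as the ligand enantiomer whose copper hydride delivers hydrogen to the face of C8 that leads to (8R). If the sense of induction is the opposite, the equally available (S)-ligand takes its place and nothing else changes.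

Step 1
Reactants: 1 4-bromo-2,6-dimethoxyphenol
Product: 2 2-(benzyloxy)-5-bromo-1,3-dimethoxybenzene
Conditions: BnBr, K2CO3, DMF, 25 °C
Reagents that add atoms: benzyl bromide, BrCc1ccccc1
Why: Williamson ether synthesis on the acidic phenol should give a benzyl ether that withstands organolithium, iodine and copper hydride chemistry until the final hydrogenolysis.

Step 2
Reactants: 2 2-(benzyloxy)-5-bromo-1,3-dimethoxybenzene
Product: 5 2-[4-(benzyloxy)-3,5-dimethoxybenzyl]-4,4,5,5-tetramethyl-1,3,2-dioxaborolane, via aryllithium 3 (not isolated), via chloromethyl boronate complex 4 (not isolated)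
Conditions: n-BuLi, THF, −78 °C; ClCH2Bpin, −78 °C to 25 °C
Reagents that add atoms: 2-(chloromethyl)-4,4,5,5-tetramethyl-1,3,2-dioxaborolane, ClCB1OC(C)(C)C(C)(C)O1
Why: Bromine–lithium exchange gives aryllithium 3, which adds to boron to form 4, and the electron-rich aryl group then displaces chloride in a Matteson-type 1,2-metallate rearrangement, so C7' arrives with boron already on it.

Step 3
Reactants: 6 2,4,6-triisopropylbenzoic acid
Product: 7 ethyl 2,4,6-triisopropylbenzoate
Conditions: EtI, K2CO3, DMF, 25 °C
Reagents that add atoms: iodoethane, CCI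
Why: SN2 O-alkylation of the carboxylate avoids attack at the shielded carbonyl group, which is the usual way to esters of this hindered acid.

Step 4
Reactants: 7 ethyl 2,4,6-triisopropylbenzoate; 5 2-[4-(benzyloxy)-3,5-dimethoxybenzyl]-4,4,5,5-tetramethyl-1,3,2-dioxaborolane
Product: 10 (R)-2-{1-[4-(benzyloxy)-3,5-dimethoxyphenyl]propan-2-yl}-4,4,5,5-tetramethyl-1,3,2-dioxaborolane, via lithiated benzoate 8 (not isolated), via boronate complex 9 (not isolated)
Conditions: 7, s-BuLi, (−)-sparteine, Et2O, −78 °C; add 5, −78 °C; then 35 °C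
Reagents that add atoms: none
Why: Lithiation–borylation: sparteine-directed (Hoppe-type) deprotonation removes the pro-S hydrogen of 7 to give configurationally stable (S)-8, boron is taken up with retention to give 9, and the benzyl group migrates from boron to carbon antiperiplanar to the leaving benzoate with inversion, which sets C8' as (R) under reagent control.

Step 5
Reactants: 10 (R)-2-{1-[4-(benzyloxy)-3,5-dimethoxyphenyl]propan-2-yl}-4,4,5,5-tetramethyl-1,3,2-dioxaborolane
Product: 13 (R)-2-(benzyloxy)-5-(2,3-dimethylbut-3-en-1-yl)-1,3-dimethoxybenzene, via isopropenyl boronate complex 11 (not isolated), via beta-iodo boronic ester 12 (not isolated)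
Conditions: 2-bromopropene, t-BuLi (2 equiv), THF, −78 °C; add 10; I2, THF, −78 °C; NaOMe, MeOH, −78 °C to 25 °C
Reagents that add atoms: 2-bromopropene (used as isopropenyllithium), C=C(C)Br
Why: Zweifel olefination: iodine activates the isopropenyl group of 11, C8' migrates from boron to carbon with retention of its configuration to give 12, and methoxide-induced anti elimination of boron and iodide can deliver only the terminal C7=C8 alkene.

Step 6
Reactants: 14 5-bromo-2-hydroxy-3-methoxybenzaldehyde
Product: 16 5-bromo-3-methoxybenzene-1,2-diol, via aryl formate 15 (not isolated)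
Conditions: 30% aq H2O2, NaOH, H2O, N2, 0 to 25 °C; then HCl
Reagents that add atoms: hydrogen peroxide, OO
Why: Dakin oxidation: hydroperoxide adds to the aldehyde, the electron-rich aryl group migrates to oxygen to give formate 15 and saponification frees the catechol, which places bromine para to the central oxygen, a pattern that direct bromination of 3-methoxycatechol would not secure.

Step 7
Reactants: 16 5-bromo-3-methoxybenzene-1,2-diol
Product: 17 1,2-bis(benzyloxy)-5-bromo-3-methoxybenzene
Conditions: BnBr (2.2 equiv), K2CO3, DMF, 25 to 50 °C, N2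
Reagents that add atoms: benzyl bromide, BrCc1ccccc1
Why: Double Williamson ether synthesis masks both acidic catechol hydroxyl groups, which would quench the copper hydride and the base of the key step, as ethers that leave together with the ring B benzyl group.

Step 8
Reactants: 13 (R)-2-(benzyloxy)-5-(2,3-dimethylbut-3-en-1-yl)-1,3-dimethoxybenzene; 17 1,2-bis(benzyloxy)-5-bromo-3-methoxybenzene
Product: 19 (2R,3R)-1-[3,4-bis(benzyloxy)-5-methoxyphenyl]-4-[4-(benzyloxy)-3,5-dimethoxyphenyl]-2,3-dimethylbutane, via alkylcopper 18 (not isolated)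
Conditions: CuOAc (5 mol %), (R)-DTBM-SEGPHOS, [Pd(cinnamyl)Cl]2 (2 mol %), BrettPhos, MePh2SiH, NaOSiMe3, THF, 45 °C
Reagents that add atoms: none
Why: Copper hydride bound to DTBM-SEGPHOS, formed from CuOAc, NaOSiMe3 and the silane, adds across C7=C8 of 13 with copper on the terminal C7 and hydride on C8 to give primary alkylcopper 18. In parallel BrettPhos-bound zerovalent palladium inserts into the C1–Br bond of 17, 18 passes its alkyl group to the divalent arylpalladium bromide, reductive elimination forms C7–C1, and NaOSiMe3 plus silane turn the copper bromide back into copper hydride. The closest known reaction type is the dual CuH/Pd anti-Markovnikov enantioselective hydroarylation of unactivated 1,1-disubstituted alkenes with aryl bromides. No ring is closed. The one new stereocentre, C8, is fixed in the irreversible hydrocupration by the chiral ligand pocket, which has only to tell the small C9 methyl from the branched C8' substituent, so ligand control should override the weak bias of the resident C8' centre, which itself is not touched. The step needs anti-Markovnikov regioselectivity, secured by the 1,1-disubstitution that disfavours a tertiary alkylcopper, and coupling faster than reduction of 17 or beta-hydride elimination, secured by the bulky biaryl phosphine and by the absence of acidic or reducible groups once all phenols are benzylated.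

Step 9
Reactants: 19 (2R,3R)-1-[3,4-bis(benzyloxy)-5-methoxyphenyl]-4-[4-(benzyloxy)-3,5-dimethoxyphenyl]-2,3-dimethylbutane
Product: 20 sauriol B
Conditions: H2 (1 atm), 10% Pd/C, EtOAc/MeOH, 25 °C
Reagents that add atoms: none
Why: Catalytic hydrogenolysis of the three benzyl aryl ethers under neutral conditions should touch neither the methyl ethers nor the two stereocentres and spares the oxidation-prone catechol any acid, base or oxidant.

Compound list
1 | 4-bromo-2,6-dimethoxyphenol | COc1cc(Br)cc(OC)c1O | starting material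
2 | 2-(benzyloxy)-5-bromo-1,3-dimethoxybenzene | COc1cc(Br)cc(OC)c1OCc1ccccc1 | intermediate
3 | [4-(benzyloxy)-3,5-dimethoxyphenyl]lithium | COc1cc([Li])cc(OC)c1OCc1ccccc1 | intermediate
4 | lithium [4-(benzyloxy)-3,5-dimethoxyphenyl](chloromethyl)(pinacolato)borate | [Li+].COc1cc(cc(OC)c1OCc1ccccc1)[B-]1(CCl)OC(C)(C)C(C)(C)O1 | intermediate
5 | 2-[4-(benzyloxy)-3,5-dimethoxybenzyl]-4,4,5,5-tetramethyl-1,3,2-dioxaborolane | COc1cc(CB2OC(C)(C)C(C)(C)O2)cc(OC)c1OCc1ccccc1 | intermediate
6 | 2,4,6-triisopropylbenzoic acid | CC(C)c1cc(C(C)C)c(C(=O)O)c(C(C)C)c1 | starting material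
7 | ethyl 2,4,6-triisopropylbenzoate | CCOC(=O)c1c(C(C)C)cc(C(C)C)cc1C(C)C | intermediate
8 | (S)-1-lithioethyl 2,4,6-triisopropylbenzoate (sparteine-bound) | [Li][C@@H](C)OC(=O)c1c(C(C)C)cc(C(C)C)cc1C(C)C | intermediate
9 | lithium [4-(benzyloxy)-3,5-dimethoxybenzyl][(S)-1-(2,4,6-triisopropylbenzoyloxy)ethyl](pinacolato)borate | [Li+].COc1cc(C[B-]2(OC(C)(C)C(C)(C)O2)[C@@H](C)OC(=O)c2c(C(C)C)cc(C(C)C)cc2C(C)C)cc(OC)c1OCc1ccccc1 | intermediate
10 | (R)-2-{1-[4-(benzyloxy)-3,5-dimethoxyphenyl]propan-2-yl}-4,4,5,5-tetramethyl-1,3,2-dioxaborolane | COc1cc(C[C@@H](C)B2OC(C)(C)C(C)(C)O2)cc(OC)c1OCc1ccccc1 | intermediate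
11 | lithium {(R)-1-[4-(benzyloxy)-3,5-dimethoxyphenyl]propan-2-yl}(isopropenyl)(pinacolato)borate | [Li+].COc1cc(C[C@@H](C)[B-]2(C(C)=C)OC(C)(C)C(C)(C)O2)cc(OC)c1OCc1ccccc1 | intermediate
12 | 2-{(3R)-4-[4-(benzyloxy)-3,5-dimethoxyphenyl]-1-iodo-2,3-dimethylbutan-2-yl}-4,4,5,5-tetramethyl-1,3,2-dioxaborolane (boron-bearing carbon undefined) | COc1cc(C[C@@H](C)C(C)(CI)B2OC(C)(C)C(C)(C)O2)cc(OC)c1OCc1ccccc1 | intermediate
13 | (R)-2-(benzyloxy)-5-(2,3-dimethylbut-3-en-1-yl)-1,3-dimethoxybenzene | COc1cc(C[C@@H](C)C(C)=C)cc(OC)c1OCc1ccccc1 | intermediate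
14 | 5-bromo-2-hydroxy-3-methoxybenzaldehyde | COc1cc(Br)cc(C=O)c1O | starting material
15 | 5-bromo-2-hydroxy-3-methoxyphenyl formate | COc1cc(Br)cc(OC=O)c1O | intermediate
16 | 5-bromo-3-methoxybenzene-1,2-diol | COc1cc(Br)cc(O)c1O | intermediate
17 | 1,2-bis(benzyloxy)-5-bromo-3-methoxybenzene | COc1cc(Br)cc(OCc2ccccc2)c1OCc1ccccc1 | intermediate
18 | {(2S,3R)-4-[4-(benzyloxy)-3,5-dimethoxyphenyl]-2,3-dimethylbutyl}copper (DTBM-SEGPHOS-bound, same spatial arrangement as in 19) | [Cu]C[C@@H](C)[C@H](C)Cc1cc(OC)c(OCc2ccccc2)c(OC)c1 | intermediate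
19 | (2R,3R)-1-[3,4-bis(benzyloxy)-5-methoxyphenyl]-4-[4-(benzyloxy)-3,5-dimethoxyphenyl]-2,3-dimethylbutane (tri-O-benzyl sauriol B) | COc1cc(C[C@@H](C)[C@H](C)Cc2cc(OC)c(OCc3ccccc3)c(OC)c2)cc(OCc2ccccc2)c1OCc1ccccc1 | intermediate
20 | sauriol B, 5-[(2R,3R)-4-(4-hydroxy-3,5-dimethoxyphenyl)-2,3-dimethylbutyl]-3-methoxybenzene-1,2-diol | COc1cc(C[C@@H](C)[C@H](C)Cc2cc(OC)c(O)c(OC)c2)cc(O)c1O | target

Total step count: 9. Longest linear sequence: 6 steps (steps 1, 2, 4, 5, 8 and 9, from 1).

Steps most likely to fail

Step 8. Hydrocupration of the branched alkene may be slow, so that reduction of the aryl bromide overtakes coupling. The resident C8' centre may also oppose the ligand and erode facial selectivity.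
- The fallback sets out from 10 and comes back at 19. It sets C8 by reagent control and adds C7 as a separate carbon.
- Ester 7 is deprotonated with s-BuLi/(+)-sparteine to (R)-1-lithioethyl 2,4,6-triisopropylbenzoate F1.
- F1 homologates 10 by lithiation–borylation to 2-{(2S,3R)-4-[4-(benzyloxy)-3,5-dimethoxyphenyl]-3-methylbutan-2-yl}-4,4,5,5-tetramethyl-1,3,2-dioxaborolane F2.
- Chloromethyllithium (BrCH2Cl, n-BuLi, THF, −78 °C) then inserts C7 by Matteson homologation. This gives 2-{(2R,3R)-4-[4-(benzyloxy)-3,5-dimethoxyphenyl]-2,3-dimethylbutyl}-4,4,5,5-tetramethyl-1,3,2-dioxaborolane F3.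
- Suzuki–Miyaura coupling with 17 (Pd(OAc)2, RuPhos, K2CO3, toluene/H2O, 80 °C) forms the same C7–C1 bond and gives 19.

Step 4. Three things may go wrong: incomplete enantioselection in the deprotonation, removal of the acidic benzylic hydrogen next to boron in 5 in place of addition to boron, or migration of a pinacol oxygen instead of the benzyl group.
- The fallback sets out from 2 and comes back at 13. It sets C8' by catalysis instead of by a chiral carbenoid.
- The CuH/Pd hydroarylation of step 8 is used with the same ligand enantiomer, because C8 and C8' are related by the latent twofold axis of the chain.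
- It joins 2 to commercial 2,3-dimethylbut-3-en-2-ol. An extra equivalent of silane covers silylation of the hydroxyl group, which acidic methanol reverses on work-up.
- The product is (R)-4-[4-(benzyloxy)-3,5-dimethoxyphenyl]-2,3-dimethylbutan-2-ol F4.
- Dehydration with SOCl2/pyridine at 0 °C removes a hydrogen from the more accessible methyl groups to give 13. Any tetrasubstituted alkene isomer is separated on AgNO3-impregnated silica.

Step 5. Formation of the hindered boronate complex may be incomplete, iodine may attack electron-rich ring B, or material may be lost by protodeboronation during the elimination.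
- The fallback sets out from 7 (with 2 as coupling partner) and comes back at 13. It brings the isopropenyl group in as the migrating group, so no iodine-induced olefination is needed.
- (R)-1-Lithioethyl 2,4,6-triisopropylbenzoate F1, made again from 7 with s-BuLi/(+)-sparteine, homologates commercial isopropenylboronic acid pinacol ester. This gives (S)-4,4,5,5-tetramethyl-2-(3-methylbut-3-en-2-yl)-1,3,2-dioxaborolane F5.
- Matteson homologation with chloromethyllithium gives (R)-2-(2,3-dimethylbut-3-en-1-yl)-4,4,5,5-tetramethyl-1,3,2-dioxaborolane F6.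
- Suzuki–Miyaura coupling with 2 (Pd(OAc)2, RuPhos, K2CO3, toluene/H2O, 80 °C) gives 13.

Further compounds
F1 | step 8 | (R)-1-lithioethyl 2,4,6-triisopropylbenzoate | [Li][C@H](C)OC(=O)c1c(C(C)C)cc(C(C)C)cc1C(C)C
F2 | step 8 | 2-{(2S,3R)-4-[4-(benzyloxy)-3,5-dimethoxyphenyl]-3-methylbutan-2-yl}-4,4,5,5-tetramethyl-1,3,2-dioxaborolane | CC1(C)OB(OC1(C)C)[C@@H](C)[C@H](C)Cc1cc(OC)c(OCc2ccccc2)c(OC)c1
F3 | step 8 | 2-{(2R,3R)-4-[4-(benzyloxy)-3,5-dimethoxyphenyl]-2,3-dimethylbutyl}-4,4,5,5-tetramethyl-1,3,2-dioxaborolane | CC1(C)OB(OC1(C)C)C[C@@H](C)[C@H](C)Cc1cc(OC)c(OCc2ccccc2)c(OC)c1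
F4 | step 4 | (R)-4-[4-(benzyloxy)-3,5-dimethoxyphenyl]-2,3-dimethylbutan-2-ol | CC(C)(O)[C@H](C)Cc1cc(OC)c(OCc2ccccc2)c(OC)c1
F5 | step 5 | (S)-4,4,5,5-tetramethyl-2-(3-methylbut-3-en-2-yl)-1,3,2-dioxaborolane | C=C(C)[C@H](C)B1OC(C)(C)C(C)(C)O1
F6 | step 5 | (R)-2-(2,3-dimethylbut-3-en-1-yl)-4,4,5,5-tetramethyl-1,3,2-dioxaborolane | C=C(C)[C@H](C)CB1OC(C)(C)C(C)(C)O1
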